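**Assumption:** the SMILES decodes to the cis-(6aR,11aR) pterocarpan; pterocarpan numbering (O5, C6, C6a, C6b, C7–C10, C10a, O11, C11a, C11b, C1–C4, C4a) is used throughout, and "prenyl" means 3-methylbut-2-en-1-yl.

## Retrosynthetic overview

1. Target ⇐ 9-O-allyl ether (Pd deallylation) ⇐ D-ring dimethylpyran by propargyl-ether Claisen/oxa-6π at C7 from the 8-OH of pterocarpan phenol 20.
2. 20 (furan B ring, C6a–C6b and C11a–O11 bonds, both stereocentres, D-ring aromatisation) ⇐ catalytic enantioselective formal [3+2] of bis-chromene 11 with 2-allyloxy-3-prenyl-1,4-benzoquinone 19 (the new step).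
3. 11 ⇐ resorcinol: chromanone → chromenol → C6 formylation → O-allylation / methylenation / RCM.
4. 19 ⇐ resorcinol: bis-MOM, C2 lithiation/prenylation, deprotection, mono-allylation, Fremy oxidation.
5. Ring order: A-ring pyran → C ring (RCM) → B ring with D-ring aromatisation (key step) → D-ring pyran last.

## Route

### Fragment A: bis-chromene 11

**Step 1**
Reactants: 1 resorcinol; 2 3-methylbut-2-enoic acid
Product: 3 7-hydroxy-2,2-dimethylchroman-4-one
Conditions: P2O5/MeSO3H (Eaton's reagent), 70 °C
Reagents that add atoms: 3-methylbut-2-enoic acid, CC(C)=CC(=O)O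
Why: Friedel–Crafts acylation at C4 of resorcinol followed by oxa-Michael closure of the ortho OH gives the 7-hydroxychromanone in one pot.

**Step 2**
Reactants: 3
Product: 4 2,2-dimethyl-2H-chromen-7-ol
Conditions: LiAlH4, THF, 0 °C → reflux; then 2 M HCl, THF, rt
Reagents that add atoms: none
Why: hydride reduction to the chroman-4-ol, then acid-catalysed E1 dehydration of the para-oxygenated benzylic alcohol.

**Step 3**
Reactants: 4; 5 paraformaldehyde
Product: 6 7-hydroxy-2,2-dimethyl-2H-chromene-6-carbaldehyde
Conditions: MgCl2, Et3N, (CH2O)n, MeCN, reflux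
Reagents that add atoms: formaldehyde (as paraformaldehyde), C=O
Why: Mg-phenoxide-directed ortho-formylation (Casnati–Skattebøl) goes to the less hindered ortho carbon C6 (para to O1) rather than C8, which is flanked by two oxygens; this fixes the linear pyran pattern.

**Step 4**
Reactants: 6; 7 allyl bromide
Product: 8 7-(allyloxy)-2,2-dimethyl-2H-chromene-6-carbaldehyde
Conditions: K2CO3, DMF, 50 °C
Reagents that add atoms: allyl bromide, C=CCBr
Why: Williamson O-alkylation of the phenol.

**Step 5**
Reactants: 8; 9 methyltriphenylphosphonium bromide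
Product: 10 7-(allyloxy)-2,2-dimethyl-6-vinyl-2H-chromene
Conditions: Ph3PCH3Br, KOtBu, THF, 0 °C → rt
Reagents that add atoms: methyltriphenylphosphonium bromide (CH2 donor), C[P+](c1ccccc1)(c1ccccc1)c1ccccc1.[Br-]
Why: Wittig methylenation of the aryl aldehyde.

**Step 6**
Reactants: 10
Product: 11 2,2-dimethyl-2H,8H-pyrano[3,2-g]chromene (linear bis-chromene; C6=C7 alkene flanked by C8H2, C3=C4 alkene flanked by CMe2)
Conditions: Grubbs II (2 mol%), CH2Cl2, 40 °C
Reagents that add atoms: none (ethylene lost)
Why: ring-closing metathesis of the styrene/allyl ether pair gives the 2H-chromene; the endocyclic cis-alkene of the other pyran is inert.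

### Fragment B: quinone 19

**Step 7**
Reactants: 1 resorcinol; 12 chloromethyl methyl ether
Product: 13 1,3-bis(methoxymethoxy)benzene
Conditions: MOMCl (2.5 eq), i-Pr2NEt, CH2Cl2, 0 °C → rt
Reagents that add atoms: MOMCl, COCCl
Why: standard acetal protection; the two OMOM groups later direct lithiation to C2.

**Step 8**
Reactants: 13; 14 prenyl bromide
Product: 15 1,3-bis(methoxymethoxy)-2-(3-methylbut-2-en-1-yl)benzene
Conditions: n-BuLi, THF, 0 °C → rt; then CuI (10 mol%), 14, −78 °C → rt
Reagents that add atoms: prenyl bromide, CC(C)=CCBr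
Why: directed ortho-metalation at the doubly activated C2, then SN2 alkylation of the aryl metal.

**Step 9**
Reactants: 15
Product: 16 2-(3-methylbut-2-en-1-yl)benzene-1,3-diol
Conditions: p-TsOH·H2O (0.2 eq), MeOH, 40 °C (stop at full conversion)
Reagents that add atoms: none
Why: mild acetal methanolysis; short, dilute-acid conditions avoid cyclisation of the ortho-prenylphenol to a chroman.

**Step 10**
Reactants: 16; 7 allyl bromide
Product: 17 3-(allyloxy)-2-(3-methylbut-2-en-1-yl)phenol
Conditions: allyl bromide (1.0 eq), K2CO3, acetone, reflux; recycle recovered 16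
Reagents that add atoms: allyl bromide, C=CCBr
Why: statistical mono-Williamson etherification of a symmetrical diol, so no regiochemical issue.

**Step 11**
Reactants: 17; 18 Fremy's salt
Product: 19 2-(allyloxy)-3-(3-methylbut-2-en-1-yl)cyclohexa-2,5-diene-1,4-dione
Conditions: (KSO3)2NO, KH2PO4 buffer, acetone/H2O, rt
Reagents that add atoms: potassium nitrosodisulfonate (O donor), [O]N(S(=O)(=O)[O-])S(=O)(=O)[O-].[K+].[K+]
Why: Teuber oxidation of a phenol with a free para position gives the p-quinone; the new C=O is next to the allyloxy carbon.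

### Union and endgame

**Step 12 (key step)**
Reactants: 11 (1.3 eq); 19 (1.0 eq)
Product: 20 (6aR,11aR)-9-(allyloxy)-8-hydroxy-10-prenylpterocarpan carrying a 2,2-dimethyl-2H-pyran fused at C2–C3 (pyran O on C3, CH=CH on C2)
Conditions: (R)-o-tolyl-diphenylprolinol oxazaborolidine·HNTf2 (20 mol%; precursor Cc1ccccc1B1OC(c2ccccc2)(c2ccccc2)[C@H]2CCCN12 + Tf2NH), CH2Cl2, 4 Å MS, −78 → −20 °C
Reagents that add atoms: none (both reactants are fully incorporated)
Why: Proposed new method: the cationic chiral oxazaborolidinium binds C1=O of 19 (lone pair anti to O-allyl, C6–H···O contact), making C5 the electrophilic carbon and stacking the C5=C6 bond on a catalyst phenyl so one quinone face is open; the CH2-flanked alkene carbon of 11 (the CMe2-flanked alkene is sterically shielded) adds to C5 in an endo, arene-over-quinone orientation, the o,p-dioxygenated benzylic cation is trapped on the same face by the C4 carbonyl oxygen (directly or via a cyclobutane that undergoes 1,3-shift), and tautomerisation aromatises the D ring, so C6a and C11a form cis by ring constraint with (6aR,11aR) set by the catalyst, and the regiochemistry places 8-OH (from C1=O), 9-O-allyl, 10-prenyl and O11 (from C4=O) correctly; the closest known reaction types are the stoichiometric Ti(IV)-promoted formal [3+2] of 2-alkoxy-1,4-benzoquinones with 2H-chromenes and styrenes and the oxazaborolidinium-catalysed enantioselective [3+2] of 2-methoxybenzoquinone with a cyclic enol ether, neither shown catalytically and asymmetrically on 2H-chromenes or 3-alkyl-2-alkoxyquinones; the (R)-catalyst is assigned from this shielding model, the sense of induction is not certain, and the (S)-catalyst is used instead if the first run gives the antipode.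

**Step 13**
Reactants: 20; 21 3-chloro-3-methylbut-1-yne
Product: 22 the 8-O-(2-methylbut-3-yn-2-yl) ether of 20, (6aR,11aR)
Conditions: 21 (3 eq), DBU, CuCl2·2H2O (1 mol%), MeCN, 0 °C → rt
Reagents that add atoms: 3-chloro-3-methylbut-1-yne, CC(C)(Cl)C#C
Why: Cu-catalysed O-propargylation of the only free phenol via a copper allenylidene; the stereocentres are untouched.

**Step 14**
Reactants: 22
Product: 23 (6aR,11aR)-9-O-allyl ether of the target (D-ring 2,2-dimethylpyran: O on C8, CH=CH on C7)
Conditions: o-xylene, BHT (cat.), 140 °C
Reagents that add atoms: none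
Why: aryl propargyl ether Claisen rearrangement to C7 (the only free ortho position), then 1,5-H shift and oxa-6π electrocyclisation give the chromene; the allyl ether has both ortho positions blocked and survives.

**Step 15**
Reactants: 23
Product: 24 Lespecyrtin E4, (6aR,11aR)
Conditions: Pd(PPh3)4 (5 mol%), morpholine, THF, rt
Reagents that add atoms: none
Why: Tsuji–Trost deallylation via π-allyl-Pd with an amine scavenger frees the 9-OH under neutral conditions that leave the prenyl group, both chromenes and the acid-labile benzylic C11a–O bond intact.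

## Compound list

1 | resorcinol | Oc1cccc(O)c1 | starting material
2 | 3-methylbut-2-enoic acid | CC(C)=CC(=O)O | starting material
3 | 7-hydroxy-2,2-dimethylchroman-4-one | CC1(C)CC(=O)c2ccc(O)cc2O1 | intermediate
4 | 2,2-dimethyl-2H-chromen-7-ol | CC1(C)C=Cc2ccc(O)cc2O1 | intermediate
5 | paraformaldehyde (formaldehyde unit) | C=O | starting material
6 | 7-hydroxy-2,2-dimethyl-2H-chromene-6-carbaldehyde | CC1(C)C=Cc2cc(C=O)c(O)cc2O1 | intermediate
7 | allyl bromide | C=CCBr | starting material
8 | 7-(allyloxy)-2,2-dimethyl-2H-chromene-6-carbaldehyde | CC1(C)C=Cc2cc(C=O)c(OCC=C)cc2O1 | intermediate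
9 | methyltriphenylphosphonium bromide | C[P+](c1ccccc1)(c1ccccc1)c1ccccc1.[Br-] | starting material
10 | 7-(allyloxy)-2,2-dimethyl-6-vinyl-2H-chromene | CC1(C)C=Cc2cc(C=C)c(OCC=C)cc2O1 | intermediate
11 | 2,2-dimethyl-2H,8H-pyrano[3,2-g]chromene | CC1(C)C=Cc2cc3C=CCOc3cc2O1 | intermediate
12 | chloromethyl methyl ether | COCCl | starting material
13 | 1,3-bis(methoxymethoxy)benzene | COCOc1cccc(OCOC)c1 | intermediate
14 | prenyl bromide (1-bromo-3-methylbut-2-ene) | CC(C)=CCBr | starting material
15 | 1,3-bis(methoxymethoxy)-2-prenylbenzene | COCOc1cccc(OCOC)c1CC=C(C)C | intermediate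
16 | 2-prenylbenzene-1,3-diol | CC(C)=CCc1c(O)cccc1O | intermediate
17 | 3-(allyloxy)-2-prenylphenol | CC(C)=CCc1c(O)cccc1OCC=C | intermediate
18 | Fremy's salt (potassium nitrosodisulfonate) | [O]N(S(=O)(=O)[O-])S(=O)(=O)[O-].[K+].[K+] | starting material
19 | 2-(allyloxy)-3-prenyl-1,4-benzoquinone | CC(C)=CCC1=C(OCC=C)C(=O)C=CC1=O | intermediate
20 | (6aR,11aR)-9-allyloxy-8-hydroxy-10-prenyl-[2,2-dimethylpyrano-(C2,C3)]pterocarpan | CC(C)=CCc1c(OCC=C)c(O)cc2c1O[C@H]1c3cc4c(cc3OC[C@@H]21)OC(C)(C)C=C4 | intermediate
21 | 3-chloro-3-methylbut-1-yne | CC(C)(Cl)C#C | starting material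
22 | 8-O-(1,1-dimethylpropargyl) ether of 20, (6aR,11aR) | CC(C)=CCc1c(OCC=C)c(OC(C)(C)C#C)cc2c1O[C@H]1c3cc4c(cc3OC[C@@H]21)OC(C)(C)C=C4 | intermediate
23 | 9-O-allyl Lespecyrtin E4, (6aR,11aR) | CC(C)=CCc1c(OCC=C)c2c(c3c1O[C@H]1c4cc5c(cc4OC[C@@H]31)OC(C)(C)C=C5)C=CC(C)(C)O2 | intermediate
24 | Lespecyrtin E4, (6aR,11aR) | CC(C)=CCc1c(O)c2c(c3c1O[C@H]1c4cc5c(cc4OC[C@@H]31)OC(C)(C)C=C5)C=CC(C)(C)O2 | target

## Summary

Total steps: 15.
Longest linear sequence: 10 (steps 1–6, then 12–15); the quinone branch is 5 steps (7–11).

Three steps most likely to fail: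

1. **Step 12 (proposed new method).** Risks are low turnover or ee, the wrong sense of induction, competing attack at the CMe2-flanked alkene, and stalled cyclobutane adducts. Fallback (known chemistry, different bond construction): make the corresponding 2'-O-protected isoflavone by Suzuki coupling of the linear pyrano-3-iodochromone with a D-ring arylboronate, set both stereocentres by Ru(II)–TsDPEN asymmetric transfer hydrogenation with dynamic kinetic resolution to the cis-isoflavan-4-ol, and close the furan ring by acid-mediated cyclisation to 20.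
2. **Step 3.** Risks are C6 versus C8 formylation and the lability of the free phenolic chromene 4 (which also affects step 2). Fallback: carry the A-ring pyran saturated — deoxygenate 3 to 2,2-dimethylchroman-7-ol, formylate (classically C6-selective), O-allylate, then introduce the double bond by DDQ dehydrogenation to reach 8.
3. **Step 14.** Risk is decomposition or abnormal Claisen products from the advanced intermediate at the hindered C7 position. Fallback: build the D-ring pyran directly on phenol 20 by condensation with 3-methylbut-2-enal mediated by PhB(OH)2/AcOH (ortho-quinone methide then oxa-6π), which avoids the propargyl ether and the high-temperature rearrangement.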